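**The leftover.** After 20 min of stirring, this flask holds something we cannot read: the readings show 21.4% of the charged starting complex as complex with three exchanged, and the remainder stands in no column.

| setting | theta | flask |
|---|---|---|
| starting complex | 0.020 M | 0.020 M |
| incoming ligand | 2.5 equiv | 2.50 equiv |
| remark | the very flask that is asked about, followed so far |  |
| time |  | 20 min |

theta run (percent of the starting complex charged): time / min: complex with three exchanged / % = 1.50: 11.7; 2.50: 13.4; 4.00: 16.9; 6.00: 18.0; 8.00: 20.2; 12.0: 21.3; 20.0: 21.4

(standard deviation of a reading: 1 percentage point)

- Sunday's: change nothing and wait 40 min more
- Friday's: at 20 min add starting complex, 50.0% of the amount charged, then wait 40 min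
- Tuesday's: at 20 min add incoming ligand, 100% of the amount charged, then wait 40 min
- Monday's: at 20 min take out 90% of the leaving ligand then present, then wait 40 min

- additions leave the volume as it is

- complex with three exchanged, in percent of the starting complex first charged, at 20 min
- the option that brings most further complex with three exchanged ("none" if no option brings more than 2 percentage points) (Sunday's / Friday's / Tuesday's / Monday's / none)
- complex with three exchanged present, in percent of the starting complex first charged, after Sunday's
- complex with three exchanged present, in percent of the starting complex first charged, after Friday's

**The ledger.** We book the incoming ligand, 2.5 equiv per starting complex. Each complex with three exchanged takes 3, so by this count incoming ligand is the limiting reagent. The product entry holds 0.642, and 1.858 stays unread, which closes the books but does not say where that entry sits.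

**The price.** Dividing charge by reading gives 11.7 equiv, our ligand price, the incoming ligand charged per complex with three exchanged obtained. A clean book would cost 3, so the excess is either still free or paid into something unread. The last two readings, 21.3% and 21.4%, agree within the scatter, so we commit to about 21.4% now. The readings do not show which way the excess went, so we stop here.

**The forecast.** It takes the flat end as a balance: “I read this as equilibrium”. It gives 21.4% (range 20.5% to 22.3%), 21.6% after Sunday's, 23.5% after Friday's, and names Tuesday's as best.

**The flask.** The flask gives 21.3% now and 21.5% after Sunday's, but 0.136% after Friday's, a change of −21 percentage points. Tuesday's brings 0.75 points and Monday's 0.17 points, both under the margin of 2 points, so the answer is none. At 20.0 min in this flask, free starting complex, the first charge to run out, stands at 0% and free incoming ligand at 14.0% of its charge, so 86.0% of the charged incoming ligand was spent. Counted on that spent part, the price is 10.1 equiv.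

    complex with one exchanged + incoming ligand → leaving ligand + complex with two exchanged (k = 0.361 M⁻¹ s⁻¹)
    complex with two exchanged + incoming ligand → leaving ligand + complex with three exchanged (k = 1.48 M⁻¹ s⁻¹)
    complex with two exchanged → side product B (k = 0.0713 s⁻¹)
    crystals ⇌ leaving ligand, rate k4*(cs4 - [leaving ligand]) while solid is left; crystals form when [leaving ligand] > cs4 (solubility = 4.40 mM, k = 2.84 s⁻¹)
    starting complex + incoming ligand → leaving ligand + complex with one exchanged (k = 0.858 M⁻¹ s⁻¹)
    starting complex + complex with three exchanged → side product A (k = 1.65 M⁻¹ s⁻¹)

**The reason.** The main reason for the high price is the conversion of complex with two exchanged into side product B. With that step struck out, the flask reaches 67.2% at 20 min instead of 21.3%, and its price falls from 11.7 equiv to 3.72 equiv, against the clean 3. The neighbour flask charged with 1.50 equiv keeps 0.32% of its ligand and obtains 0.897%. Its price is 167 equiv, which is 14.3 times this flask's, or 1.15 decades higher.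

(The data are calculated with constants of no real substance, and the scatter is random.)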